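## Retrosynthetic overview

1. Ketoemblide ⇒ open the 14-membered carbocycle at the C(sp3)–C(sp2) bond next to the isopropyl-bearing alkene: a Ni-electrocatalytic decarboxylative macro-alkenylation of seco acid 17 (alkyl carboxylic acid + (Z,Z)-dienyl iodide), done last.
2. 17 ⇒ Z-selective Still–Gennari olefination of phosphonate 11 with (Z)-β-iodoenal 15 (three steps from 3-methylbut-1-yne); this sets the (Z)-enoate.
3. 11 ⇒ Michael addition of the Still–Gennari reagent to vinyl ketone 9, made from the linalool vinyl group by Wacker oxidation and α-methylenation.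
4. Oxepinone 7 (first ring) ⇒ ozonolysis and intramolecular HWE of (S)-linalyl phosphonoacetate 5, itself from (S)-linalool, diethylphosphonoacetic acid and tert-butyl acrylate.
5. Ring order: 7-membered lactone (step 3), then 14-membered carbocycle (step 12). The only stereocentre is the linalool carbinol carbon, carried through unchanged.

Assumption: (S)-(+)-linalool (coriandrol, the coriander-oil enantiomer) is purchasable in high ee; its carbinol carbon maps directly onto the (S)-configured quaternary C–O carbon of the target (vinyl → ketone carbon).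

## Route

**Step 1**
Reactants: 1 (S)-(+)-linalool; 2 2-(diethoxyphosphoryl)acetic acid
Product: 3 (3S)-3,7-dimethylocta-1,6-dien-3-yl 2-(diethoxyphosphoryl)acetate
Conditions: DCC, DMAP (cat.), CH2Cl2, 0 °C → rt
Reagents that add atoms: 2-(diethoxyphosphoryl)acetic acid (2), OC(=O)CP(=O)(OCC)OCC
Why: Steglich esterification, the standard way to put a phosphonoacetate on a hindered tertiary carbinol; the C–O bond of the stereocentre is not broken, so configuration is retained.

**Step 2**
Reactants: 3; 4 tert-butyl acrylate
Product: 5 5-tert-butyl 1-[(3S)-3,7-dimethylocta-1,6-dien-3-yl] 2-(diethoxyphosphoryl)pentanedioate (epimers at the phosphonate carbon)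
Conditions: 4 (1.05 equiv), NaH (15 mol%), THF, 0 °C → rt
Reagents that add atoms: tert-butyl acrylate (4), C=CC(=O)OC(C)(C)C
Why: Base-catalysed Michael addition of the phosphonoacetate anion adds the two ring CH2 groups plus a masked carboxyl (the later radical precursor); the new stereocentre is destroyed in step 3.

**Step 3**
Reactants: 5
Product: 7 tert-butyl 3-[(7S)-7-ethenyl-7-methyl-2-oxo-2,5,6,7-tetrahydrooxepin-3-yl]propanoate (via aldehyde 6, not isolated)
Conditions: O3 (1.0 equiv, Sudan Red 7B end point), pyridine, CH2Cl2, −78 °C; then LiCl, DBU, MeCN, rt, 5 mM (one pot)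
Reagents that add atoms: none retained in 7 (ozone, [O-][O+]=O, supplies the aldehyde oxygen of 6, which is lost in the olefination)
Why: Ozone cleaves the electron-rich trisubstituted alkene in preference to the deactivated vinyl group, and the intramolecular Horner–Wadsworth–Emmons reaction then closes the oxepinone, whose ring size forces the required cis relationship between the lactone carbonyl and the ring CH2.

**Step 4**
Reactants: 7
Product: 8 tert-butyl 3-[(7S)-7-acetyl-7-methyl-2-oxo-2,5,6,7-tetrahydrooxepin-3-yl]propanoate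
Conditions: Pd(Quinox)Cl2 (5 mol%), AgSbF6 (12 mol%), aq. TBHP, CH2Cl2, 0 °C → rt
Reagents that add atoms: tert-butyl hydroperoxide, CC(C)(C)OO (ketone oxygen)
Why: TBHP-mediated Tsuji–Wacker oxidation (achiral Quinox ligand) gives the methyl ketone from terminal alkenes carrying an allylic acyloxy group; the enoate and tert-butyl ester are inert and the quaternary stereocentre cannot epimerise.

**Step 5**
Reactants: 8
Product: 9 tert-butyl 3-[(7S)-7-methyl-2-oxo-7-(prop-2-enoyl)-2,5,6,7-tetrahydrooxepin-3-yl]propanoate
Conditions: (CH2O)n, i-Pr2NH·TFA, TFA (10 mol%), THF, 65 °C; used promptly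
Reagents that add atoms: formaldehyde (paraformaldehyde), C=O
Why: Mannich condensation/β-elimination (direct α-methylenation) at the only enolisable position of the ketone adds the missing CH2 as a vinyl ketone.

**Step 6**
Reactants: 9; 10 methyl 2-[bis(2,2,2-trifluoroethoxy)phosphoryl]acetate (Still–Gennari reagent)
Product: 11 methyl 2-[bis(2,2,2-trifluoroethoxy)phosphoryl]-5-[(7S)-3-(3-tert-butoxy-3-oxopropyl)-7-methyl-2-oxo-2,5,6,7-tetrahydrooxepin-7-yl]-5-oxopentanoate (epimers at the phosphonate carbon)
Conditions: 10 (1.5 equiv), DBU (20 mol%), THF, −20 → 0 °C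
Reagents that add atoms: Still–Gennari reagent (10), COC(=O)CP(=O)(OCC(F)(F)F)OCC(F)(F)F
Why: Soft Michael addition of the phosphonate carbanion to the vinyl ketone (far more electrophilic than the trisubstituted lactone enoate); excess 10 suppresses double addition.

**Step 7**
Reactants: 12 3-methylbut-1-yne
Product: 13 4-methylpent-2-yn-1-ol
Conditions: n-BuLi, THF, −78 °C; (CH2O)n, → rt
Reagents that add atoms: formaldehyde (paraformaldehyde), C=O
Why: Hydroxymethylation of the lithium acetylide.

**Step 8**
Reactants: 13
Product: 14 (Z)-3-iodo-4-methylpent-2-en-1-ol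
Conditions: Red-Al, THF, 0 °C → rt; EtOAc; then I2, −78 → 0 °C
Reagents that add atoms: iodine, II
Why: Hydroxyl-directed trans-hydroalumination of the propargylic alcohol followed by iodinolysis; the cyclic alkoxy-alanate places iodine at C3 cis to the CH2OH group.

**Step 9**
Reactants: 14
Product: 15 (Z)-3-iodo-4-methylpent-2-enal
Conditions: MnO2, CH2Cl2, rt, dark
Reagents that add atoms: none
Why: Neutral allylic oxidation with MnO2 gives the β-iodoenal without Z/E isomerisation.

**Step 10**
Reactants: 11; 15
Product: 16 methyl (2Z,4Z)-2-{3-[(7S)-3-(3-tert-butoxy-3-oxopropyl)-7-methyl-2-oxo-2,5,6,7-tetrahydrooxepin-7-yl]-3-oxopropyl}-5-iodo-6-methylhepta-2,4-dienoate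
Conditions: KHMDS (1.0 equiv), 18-crown-6, THF, −78 °C; then 15; keep cold and dark
Reagents that add atoms: (Z)-3-iodo-4-methylpent-2-enal (15), O=C/C=C(\I)C(C)C
Why: Still–Gennari olefination of the α-substituted bis(trifluoroethyl) phosphonate is kinetically Z-selective, placing CO2Me cis to the dienyl chain; the phosphonate C–H is deprotonated selectively over the ketone and the iodoalkene geometry is untouched.

**Step 11**
Reactants: 16
Product: 17 3-[(7S)-7-{(4Z,6Z)-7-iodo-4-(methoxycarbonyl)-8-methylnona-4,6-dienoyl}-7-methyl-2-oxo-2,5,6,7-tetrahydrooxepin-3-yl]propanoic acid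
Conditions: TFA/CH2Cl2 (1:4), 0 °C
Reagents that add atoms: none
Why: Acidolysis of the tert-butyl ester; the tertiary lactone C–O bond is protected from ionisation by the adjacent ketone, and the methyl ester and vinyl iodide are stable.

**Step 12**
Reactants: 17
Product: 19 ketoemblide (via N-acyloxyphthalimide 18, not isolated)
Conditions: NHPI, DIC, DMAP (cat.), CH2Cl2, rt; then NiCl2·6H2O/2,2′-bipyridine (20 mol%), AgNO3 (0.3 equiv), LiCl, DMF, (+)Mg/(−)RVC, constant current, rt, syringe-pump addition (final 2 mM), dark
Reagents that add atoms: none retained (N-hydroxyphthalimide, ON1C(=O)c2ccccc2C1=O, appears only in transient 18)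
Why: Proposed new method: an intramolecular, macrocyclising Ni-electrocatalytic decarboxylative alkenylation — cathodically formed Ni(0) adds oxidatively to the dienyl iodide with retention, reduction of the redox-active ester releases CO2 and a primary alkyl radical (its only cyclisation mode, 3-exo onto the lactone α-carbon, is slow and degenerate), and the tethered vinyl–Ni(II) captures it so that reductive elimination from Ni(III) closes the 14-membered ring with the CH2 group cis to the diene; slow addition keeps Ni in excess of free substrate so radical capture is intramolecular; the closest known reaction is the intermolecular, stereoretentive Ni-electrocatalytic coupling of NHPI esters with alkenyl iodides, which has not been used to close a carbocyclic macrocycle or on a (Z,Z)-5-iodo-2,4-dienoate.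

## Compound list

1 | (S)-(+)-linalool | C=C[C@@](C)(O)CCC=C(C)C | starting material
2 | 2-(diethoxyphosphoryl)acetic acid | OC(=O)CP(=O)(OCC)OCC | starting material
3 | (3S)-3,7-dimethylocta-1,6-dien-3-yl 2-(diethoxyphosphoryl)acetate | C=C[C@@](C)(OC(=O)CP(=O)(OCC)OCC)CCC=C(C)C | intermediate
4 | tert-butyl acrylate | C=CC(=O)OC(C)(C)C | starting material
5 | 5-tert-butyl 1-[(3S)-3,7-dimethylocta-1,6-dien-3-yl] 2-(diethoxyphosphoryl)pentanedioate | C=C[C@@](C)(OC(=O)C(CCC(=O)OC(C)(C)C)P(=O)(OCC)OCC)CCC=C(C)C | intermediate
6 | 5-tert-butyl 1-[(3S)-3-methyl-6-oxohex-1-en-3-yl] 2-(diethoxyphosphoryl)pentanedioate | C=C[C@@](C)(OC(=O)C(CCC(=O)OC(C)(C)C)P(=O)(OCC)OCC)CCC=O | intermediate (not isolated)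
7 | tert-butyl 3-[(7S)-7-ethenyl-7-methyl-2-oxo-2,5,6,7-tetrahydrooxepin-3-yl]propanoate | C=C[C@@]1(C)OC(=O)C(CCC(=O)OC(C)(C)C)=CCC1 | intermediate
8 | tert-butyl 3-[(7S)-7-acetyl-7-methyl-2-oxo-2,5,6,7-tetrahydrooxepin-3-yl]propanoate | CC(=O)[C@@]1(C)OC(=O)C(CCC(=O)OC(C)(C)C)=CCC1 | intermediate
9 | tert-butyl 3-[(7S)-7-methyl-2-oxo-7-(prop-2-enoyl)-2,5,6,7-tetrahydrooxepin-3-yl]propanoate | C=CC(=O)[C@@]1(C)OC(=O)C(CCC(=O)OC(C)(C)C)=CCC1 | intermediate
10 | methyl 2-[bis(2,2,2-trifluoroethoxy)phosphoryl]acetate | COC(=O)CP(=O)(OCC(F)(F)F)OCC(F)(F)F | starting material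
11 | methyl 2-[bis(2,2,2-trifluoroethoxy)phosphoryl]-5-[(7S)-3-(3-tert-butoxy-3-oxopropyl)-7-methyl-2-oxo-2,5,6,7-tetrahydrooxepin-7-yl]-5-oxopentanoate | COC(=O)C(CCC(=O)[C@@]1(C)OC(=O)C(CCC(=O)OC(C)(C)C)=CCC1)P(=O)(OCC(F)(F)F)OCC(F)(F)F | intermediate
12 | 3-methylbut-1-yne | CC(C)C#C | starting material
13 | 4-methylpent-2-yn-1-ol | CC(C)C#CCO | intermediate
14 | (Z)-3-iodo-4-methylpent-2-en-1-ol | OC/C=C(\I)C(C)C | intermediate
15 | (Z)-3-iodo-4-methylpent-2-enal | O=C/C=C(\I)C(C)C | intermediate
16 | methyl (2Z,4Z)-2-{3-[(7S)-3-(3-tert-butoxy-3-oxopropyl)-7-methyl-2-oxo-2,5,6,7-tetrahydrooxepin-7-yl]-3-oxopropyl}-5-iodo-6-methylhepta-2,4-dienoate | COC(=O)/C(CCC(=O)[C@@]1(C)OC(=O)C(CCC(=O)OC(C)(C)C)=CCC1)=C\C=C(\C(C)C)I | intermediate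
17 | 3-[(7S)-7-{(4Z,6Z)-7-iodo-4-(methoxycarbonyl)-8-methylnona-4,6-dienoyl}-7-methyl-2-oxo-2,5,6,7-tetrahydrooxepin-3-yl]propanoic acid | COC(=O)/C(CCC(=O)[C@@]1(C)OC(=O)C(CCC(=O)O)=CCC1)=C\C=C(\C(C)C)I | intermediate
18 | N-phthalimidoyl ester of 17 | COC(=O)/C(CCC(=O)[C@@]1(C)OC(=O)C(CCC(=O)ON2C(=O)c3ccccc3C2=O)=CCC1)=C\C=C(\C(C)C)I | intermediate (not isolated)
19 | ketoemblide | COC(=O)/C1=C\C=C(\C(C)C)CCC2=CCC[C@](C)(OC2=O)C(=O)CC1 | target

## Summary

Total steps: 12. Longest linear sequence: 9 (steps 1–6, 10–12, from (S)-linalool).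

Steps most likely to fail, with fallbacks:

1. **Step 12 (proposed new macro-alkenylation).** Risks are hydrodecarboxylation or oligomers if intramolecular capture is slow, Z/E erosion at the dienyl–Ni stage, and cyclisation of the (Z,Z)-5-iodo-dienoate to a 2-pyranone if warmed. Fallback with known chemistry: form the same C–C bond intermolecularly under the established Ni-electrocatalytic conditions (acid from TFA cleavage of 8, as its NHPI ester, coupled with the TBS ether of 14). Then apply steps 5–6, desilylate, oxidise with MnO2, and close the 14-membered ring at the enoate C=C by a high-dilution intramolecular Still–Gennari olefination.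
2. **Step 4 (Wacker oxidation of a vinyl group on a quaternary, acyloxy-bearing carbon).** Risks are aldehyde formation, allylic transposition or low conversion. Fallback: ozonolyse the vinyl group of 7 to the aldehyde, add vinylmagnesium bromide at −78 °C and oxidise with Dess–Martin periodinane, which gives enone 9 directly and replaces steps 4–5.
3. **Step 3 (one-pot ozonolysis and 7-membered intramolecular HWE).** Risks are dimerisation or sluggish closure with the α-branched phosphonate. Fallback that changes the ring-forming bond from C=C to C–O: ozonolyse 1 to its lactol, olefinate intermolecularly with the bis(trifluoroethyl)/methyl-ester analogue of the phosphonate in 5 (Still–Gennari, cold quench), hydrolyse the methyl ester and close the lactone by Yamaguchi lactonisation.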